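## Analysis of the target

The target is a furanone-bridged germacranolide. Its ten-membered carbocycle (C1–C10) carries a 3(2H)-furanone built from the C1 ketone, C2=C3, an ether oxygen and C10, so that this oxygen spans C3 and C10 (an 11-oxabicyclo[6.2.1]undecane). An α-methylene-γ-butyrolactone (C11=C13, C12 carbonyl) is fused on C6–C7, C4=C5 is a cis trisubstituted olefin (methyl C15) conjugated with the furanone, and C8 bears an (R)-2-methylbutanoate. The four ring stereocentres are 6R, 7R, 8R and 10S: H6 and H7 are trans, the C8 oxygen is anti to C11 across C7–C8 and 1,3-anti to the C6 oxygen. C10 is a quaternary ether carbon (methyl C14) remote from the C6–C8 triad, so its relation to C6 has to be relayed through the ring. Sensitive groups are the α-methylene lactone (Michael acceptor), the cross-conjugated dienone (a vinylogous ester, labile to base and nucleophiles), the allylic C6–O bond and the epimerisable α-centre of the side-chain ester. The synthesis is hard because of the strained, highly unsaturated medium ring, the quaternary C10 and the 1,5-relationship between C10 and C6. The strategy rests on the five-membered ring O–C3–C2–C1–C10, in which an ether carbon (C10) sits next to a ketone (C1). This is the pattern left by an oxonium ylide [2,3]-shift, where a carbenoid at C10 is captured by an ether oxygen on C3 and an allyl group (C7–C8=C9) moves from that oxygen to C10.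

## Retrosynthetic reasoning

**31 ⇒ 30 ⇒ 28 + 29.** The C12 carbonyl is removed first, because a methylene tetrahydrofuran is far more robust than the α-methylene lactone and its CH2 is doubly activated (allylic, α to oxygen) for a late oxidation. The side-chain ester is cut next, which leaves alcohol 28 and acid 29, so the epimerisable acyl group enters only one step before the end.

**28 ⇒ 27.** The C7–C11 bond is cut. A C7 radical generated from the C7–C8 epoxide of 27 can close on a C6 propargyl ether, so one operation forms the lactone ring at the ether oxidation level, sets C7 and keeps the C8 oxygen of the epoxide.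

**27 ⇒ 26 ⇒ 24 + 25 ⇒ 23.** The epoxide comes from the E C7=C8 olefin of 26, the propargyl ether from alcohol 24 and bromide 25, and 24 from silyl ether 23. The C6 oxygen is carried as a silyl ether until the medium ring exists, and the epoxidation is placed after the furanone is formed so that C4=C5 is deactivated by conjugation.

**23 ⇒ 21.** The C2=C3 double bond is removed. Ketone 21 can enolise only toward C2 (C10 is quaternary), so the furanone follows from 21 by dehydrogenation without any regiochemical question.

**21 ⇒ 18 (key disconnection).** The O–C10 and C9–C10 bonds are cut and the O–C7 bond is restored. This turns the bridged ten-membered ring into a six-membered dihydropyran (18) that carries a vinyl group on C7 and a diazo ketone chain on C3. Two rings, two skeletal bonds and the quaternary C10 are traded for a monocycle in which the cis C4=C5 olefin and the C6 carbinol are trivial to place. The forward reaction must take the carbenoid to the ring oxygen and pass the exocyclic allyl unit to C10.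

**18 ⇒ 16 ⇒ 15 ⇒ 14.** The C1–C10 bond is cut, which gives pyranylacetic acid 16. This comes from methyl ester 15, and 15 from alcohol 14 by silylation.

**14 ⇒ 13 ⇒ 12 ⇒ 11.** Hydride reduction of pyranone 11 gives the C6 alcohol trans to the vinyl group (12), whereas the target demands it cis to the C3 side chain. An SN2 inversion through ester 13 corrects this, and with it all three ring substituents of 14 become cis.

**11 ⇒ 10 ⇒ 9.** The C3–H bond is cut, which gives hemiketal 10. Axial hydride delivery to its oxocarbenium ion makes the 2,6-cis pyran, so C3 is derived from C7. Hemiketal 10 is the oxidative ring expansion product of furyl carbinol 9, whose furan already carries the acetate unit and the C15 methyl in the right places.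

**9 ⇒ 8 ⇒ 5 + 6.** The single stereocentre of 9 (the future C7) is obtained by enzymatic resolution of racemic acetate 8. The C7–C8 bond comes from addition of vinyl Grignard reagent 6 to aldehyde 5.

**5 ⇒ 4 ⇒ 3 ⇒ 1.** Aldehyde 5 comes from formylation of furylacetate 4 at its only free α-position, and 4 from one-carbon homologation (via diazo ketone 3) of commercial acid 1. Starting from 1 fixes the 2,3,5-substitution pattern of the furan without any regiochemical ambiguity.

## Alternatives that were turned down

**Alternative 1:** The C1–C2 bond is cut and the ten-membered ring is closed last by a Nozaki–Hiyama–Kishi-type addition. CrCl2 with catalytic NiCl2 converts the iodoalkyne of open-chain aldehyde A1 into an alkynylchromium species that adds to the C1 aldehyde and gives cyclic enynol A2. Oxidation to the ynone, removal of the C10 silyl group and 5-endo closure of the tertiary alcohol would then make the furanone.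
- For: A1 already holds the lactone, the C8 ester and all four stereocentres. Nothing has to be oxidised or epoxidised on the strained ring afterwards and no new olefin geometry arises. On these two points it is stronger than the chosen route.
- Against: the ring must close around a nearly linear C4–C3≡C2–C1 unit and a cis enyne, by addition to a neopentyl aldehyde, with no driving force comparable to loss of N2. The α-methylene lactone is exposed to divalent chromium. A1 needs a long linear sequence in which C10 is set by a separate asymmetric step with no relay from C6–C8.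
- Comparison: the chosen strategy pays for the medium ring with the exothermic carbenoid/ylide cascade from a six-membered ring and derives C10 from C3.

**Alternative 2:** The organising disconnection is C7–C11. Cp2TiCl (from Cp2TiCl2 and zinc) opens a C7–C8 epoxide to the C7 radical, which cyclises on a C6 propargyl ether and leaves the C8 oxygen as a titanium alkoxide, giving methylene tetrahydrofuran A3.
- For: it is mild and neutral, keeps the C8 stereocentre of the epoxide and is as good an entry to the lactone ring as any. The chosen route uses it as step 19 (A3 has the structure of 28).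
- Against: as a strategy it covers only the last ring. Its substrate is the bridged E-cyclodecadiene epoxide 27, and the hard questions (the oxygen-bridged ten-membered ring, the quaternary C10, the E olefin the epoxide requires) stay open, as does the oxidation at C12.
- Comparison: it was kept as a late step behind a key step that answers those questions.

**Alternative 3:** The C7–C8 bond is cut. Indium inserts into the allylic C13–Br bond of bromomethyl enoate A4 and the allylindium attacks the tethered C8 aldehyde through C7 (Barbier-type, SE2′). This closes the carbocycle, sets C7 and C8 and unveils the C11=C13 methylene in hydroxy ester A5, which would be lactonised onto O6 after an exchange of protecting groups.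
- For: C12 arrives at the acid oxidation level, so no late allylic oxidation is needed, and two stereocentres form in one step under conditions that tolerate water and the furanone. In the endgame it is stronger than the chosen route.
- Against: it is an entropically costly macrocyclisation of a chain that already contains the dienone. The syn/anti outcome at C7/C8 and its relation to C6 depend on a macrocyclic transition state. The aldehyde of A4 is β to the C10 ether oxygen, so enolisation opens the furanone by β-elimination. The free 8-hydroxyl of A5 can lactonise in place of O6, and C10 must be set independently.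
- Comparison: the chosen strategy forms the ring without macrocyclisation and has C10 dictated by the bicycle, at the price of two late redox steps.

Key step: step 14

Remark: the stereodescriptors of the SMILES are taken as absolute (6R,7R,8R,10S and R in the acyl group). C1–C15 refer to the target numbering defined above; the monocyclic pyrans are numbered as pyrans (O1, side-chain carbon C2). Compounds 1, 6, 25 and 29 are commercial; diazoethane is prepared as an ether solution from commercial N-ethyl-N-nitrosourea and KOH.

## Route

Step 1
Reactants: 1 3-methylfuran-2-carboxylic acid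
Product: 3 2-diazo-1-(3-methylfuran-2-yl)ethan-1-one, via acid chloride 2 (not isolated)
Conditions: (COCl)2, DMF (cat.), CH2Cl2, 0 °C to rt; then Me3SiCHN2, THF/MeCN, 0 °C to rt
Reagents that add atoms: (trimethylsilyl)diazomethane, C[Si](C)(C)C=[N+]=[N-]
Why: First stage of an Arndt–Eistert homologation: the acid chloride acylates the diazo carbon and loss of the silyl group as Me3SiCl leaves the α-diazo ketone; the furan is inert under these conditions.

Step 2
Reactants: 3 2-diazo-1-(3-methylfuran-2-yl)ethan-1-one
Product: 4 methyl 2-(3-methylfuran-2-yl)acetate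
Conditions: PhCO2Ag (10 mol %), Et3N, MeOH, rt, dark
Reagents that add atoms: methanol, CO
Why: Silver-catalysed Wolff rearrangement gives the furyl ketene, which methanol traps as the homologated ester; this places the future C2–C1 unit next to the ring methyl.

Step 3
Reactants: 4 methyl 2-(3-methylfuran-2-yl)acetate
Product: 5 methyl 2-(5-formyl-3-methylfuran-2-yl)acetate
Conditions: POCl3, DMF, 0 °C to rt; then aq. NaOAc
Reagents that add atoms: N,N-dimethylformamide (formyl carbon), CN(C)C=O; water (formyl oxygen), O
Why: Vilsmeier–Haack formylation takes the only free α-position (C5) of the 2,3-dialkylfuran, which is also its most nucleophilic site; the ester is not affected.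

Step 4
Reactants: 5 methyl 2-(5-formyl-3-methylfuran-2-yl)acetate; 6 vinylmagnesium bromide
Product: 8 methyl 2-[5-(1-acetoxyprop-2-en-1-yl)-3-methylfuran-2-yl]acetate (racemic), via magnesium alkoxide 7 (not isolated)
Conditions: 6 (1.1 equiv), THF, −78 °C; then Ac2O, −78 to 0 °C
Reagents that add atoms: acetic anhydride, CC(=O)OC(C)=O
Why: Grignard 1,2-addition to the aldehyde is much faster at −78 °C than attack on the methyl ester, and the alkoxide is acetylated in the same flask to give the racemic acetate needed for the resolution.

Step 5
Reactants: 8 methyl 2-[5-(1-acetoxyprop-2-en-1-yl)-3-methylfuran-2-yl]acetate (racemic)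
Product: 9 methyl 2-{5-[(1R)-1-hydroxyprop-2-en-1-yl]-3-methylfuran-2-yl}acetate
Conditions: immobilised Candida antarctica lipase B, MeOH (3 equiv), t-BuOMe, 30 °C, stopped near half conversion
Reagents that add atoms: none
Why: Lipase-catalysed enantioselective alcoholysis (kinetic resolution): with furyl as the large and vinyl as the medium group the R acetate is the fast-reacting enantiomer, so the R alcohol should be released while the S enantiomer of 8 stays behind. Methanol as nucleophile leaves the methyl ester as it is, and this step sets the future C7.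

Step 6
Reactants: 9 methyl 2-{5-[(1R)-1-hydroxyprop-2-en-1-yl]-3-methylfuran-2-yl}acetate
Product: 10 methyl 2-[(6R)-6-ethenyl-2-hydroxy-3-methyl-5-oxo-5,6-dihydro-2H-pyran-2-yl]acetate (hemiketal)
Conditions: NBS (1.05 equiv), NaHCO3, NaOAc, THF/H2O (4:1), 0 °C
Reagents that add atoms: water, O
Why: Achmatowicz rearrangement: bromonium-induced oxidative opening of the furan to the cis-enedione and closure of the carbinol oxygen onto the new ketone give the pyranone hemiketal. The carbinol centre is untouched and the terminal olefin reacts more slowly than the furan.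

Step 7
Reactants: 10 methyl 2-[(6R)-6-ethenyl-2-hydroxy-3-methyl-5-oxo-5,6-dihydro-2H-pyran-2-yl]acetate
Product: 11 methyl 2-[(2S,6R)-6-ethenyl-3-methyl-5-oxo-5,6-dihydro-2H-pyran-2-yl]acetate
Conditions: Et3SiH (3 equiv), CF3CO2H (10 equiv), CH2Cl2, −40 to 0 °C
Reagents that add atoms: none
Why: Ionic hydrogenation of the hemiketal: the acid forms the cyclic oxocarbenium ion and the silane delivers hydride axially, so both groups that flank the ring oxygen end up equatorial (2,6-cis), which sets C3 from C7. Any exocyclic enol ether formed by proton loss is returned to the cation by the acid.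

Step 8
Reactants: 11 methyl 2-[(2S,6R)-6-ethenyl-3-methyl-5-oxo-5,6-dihydro-2H-pyran-2-yl]acetate
Product: 12 methyl 2-[(2S,5S,6R)-6-ethenyl-5-hydroxy-3-methyl-5,6-dihydro-2H-pyran-2-yl]acetate
Conditions: NaBH4, CeCl3·7H2O, MeOH, −78 °C
Reagents that add atoms: none
Why: Luche reduction gives clean 1,2-reduction of the enone at low temperature without touching the ester or epimerising the α-vinyl centre; axial hydride attack puts the hydroxyl equatorial, trans to the vinyl group, which is the C6 epimer of what the target needs.

Step 9
Reactants: 12 methyl 2-[(2S,5S,6R)-6-ethenyl-5-hydroxy-3-methyl-5,6-dihydro-2H-pyran-2-yl]acetate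
Product: 13 methyl 2-[(2S,5R,6R)-6-ethenyl-3-methyl-5-(4-nitrobenzoyloxy)-5,6-dihydro-2H-pyran-2-yl]acetate
Conditions: 4-nitrobenzoic acid, PPh3, DIAD, THF, 0 °C to rt
Reagents that add atoms: 4-nitrobenzoic acid, O=C(O)c1ccc(cc1)[N+](=O)[O-]
Why: Mitsunobu esterification inverts the allylic carbinol by SN2 displacement of the oxyphosphonium ion and so sets C6 cis to both neighbours of the ring oxygen. The acidic 4-nitrobenzoic acid is chosen because the alcohol is hindered, and SN2′ attack would have to occur at the fully substituted C3 of the pyran.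

Step 10
Reactants: 13 methyl 2-[(2S,5R,6R)-6-ethenyl-3-methyl-5-(4-nitrobenzoyloxy)-5,6-dihydro-2H-pyran-2-yl]acetate
Product: 14 methyl 2-[(2S,5R,6R)-6-ethenyl-5-hydroxy-3-methyl-5,6-dihydro-2H-pyran-2-yl]acetate
Conditions: K2CO3, MeOH, 0 °C to rt
Reagents that add atoms: none
Why: Methanolysis cleaves the activated aryl ester; the side-chain ester is already a methyl ester, and the β-alkoxy ester is not enolised by carbonate, so the ring stays closed.

Step 11
Reactants: 14 methyl 2-[(2S,5R,6R)-6-ethenyl-5-hydroxy-3-methyl-5,6-dihydro-2H-pyran-2-yl]acetate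
Product: 15 methyl 2-[(2S,5R,6R)-5-(tert-butyldimethylsilyloxy)-6-ethenyl-3-methyl-5,6-dihydro-2H-pyran-2-yl]acetate
Conditions: t-BuMe2SiOTf, 2,6-lutidine, CH2Cl2, −78 to 0 °C
Reagents that add atoms: tert-butyldimethylsilyl trifluoromethanesulfonate, CC(C)(C)[Si](C)(C)OS(=O)(=O)C(F)(F)F
Why: The silyl triflate silylates the hindered pseudoaxial allylic alcohol; the bulky ether is inert to the carbenoid and later biases the oxonium ylide.

Step 12
Reactants: 15 methyl 2-[(2S,5R,6R)-5-(tert-butyldimethylsilyloxy)-6-ethenyl-3-methyl-5,6-dihydro-2H-pyran-2-yl]acetate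
Product: 16 2-[(2S,5R,6R)-5-(tert-butyldimethylsilyloxy)-6-ethenyl-3-methyl-5,6-dihydro-2H-pyran-2-yl]acetic acid
Conditions: LiOH·H2O, THF/MeOH/H2O, 0 °C to rt; then 1 M HCl to pH 4, 0 °C
Reagents that add atoms: lithium hydroxide (hydroxide oxygen), [Li+].[OH-]
Why: Saponification of the unhindered methyl ester; the secondary silyl ether withstands hydroxide and a brief acidification to pH 4 in the cold.

Step 13
Reactants: 16 2-[(2S,5R,6R)-5-(tert-butyldimethylsilyloxy)-6-ethenyl-3-methyl-5,6-dihydro-2H-pyran-2-yl]acetic acid
Product: 18 1-[(2S,5R,6R)-5-(tert-butyldimethylsilyloxy)-6-ethenyl-3-methyl-5,6-dihydro-2H-pyran-2-yl]-3-diazobutan-2-one, via acid chloride 17 (not isolated)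
Conditions: 1-chloro-N,N,2-trimethylprop-1-en-1-amine, CH2Cl2, 0 °C; then CH3CHN2 (excess, Et2O), −20 to 0 °C
Reagents that add atoms: diazoethane, CC=[N+]=[N-]
Why: The α-chloroenamine forms the acid chloride under neutral conditions, which spares the silyl ether and the allylic ether; acylation of diazoethane then gives the methyl-substituted α-diazo ketone, with the excess diazoalkane scavenging HCl.

Step 14
Reactants: 18 1-[(2S,5R,6R)-5-(tert-butyldimethylsilyloxy)-6-ethenyl-3-methyl-5,6-dihydro-2H-pyran-2-yl]-3-diazobutan-2-one
Product: 21 (3S,4Z,6S,7E,10S)-6-(tert-butyldimethylsilyloxy)-3,10-epoxy-4,10-dimethylcyclodeca-4,7-dien-1-one, via copper carbenoid 19 (not isolated), via oxonium ylide 20 (not isolated)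
Conditions: Cu(hfacac)2 [copper bis(1,1,1,5,5,5-hexafluoropentane-2,4-dionate)] (5 mol %), CH2Cl2, reflux, slow addition of 18
Reagents that add atoms: none
Why: Loss of N2 to Cu(hfacac)2 gives an electrophilic copper carbenoid at C10, which is captured by a lone pair of the ring oxygen to close the five-membered ring O–C3–C2–C1–C10 (5-exo attack on oxygen) as a bicyclic oxonium ylide; the ylide then undergoes a suprafacial [2,3]-sigmatropic shift through a five-membered envelope in which C9 bonds to C10 as O–C7 breaks. The closest known reaction type is the copper-catalysed oxonium ylide formation/[2,3]-rearrangement of 2-vinyl cyclic ether diazo ketones to oxa-bridged medium-ring ketones. The furanone ring is thus closed by ylide formation, and the ten-membered carbocycle by three-atom ring expansion of the pyran, with C7–C8=C9 inserted between the oxygen and C10. The only new stereocentre, C10, is controlled by C3, because the oxygen bridge can span C3 and C10 only cis and C9 must therefore enter on the face of the five-membered ring that carries C4. The C7=C8 geometry depends on where C10 sits on the oxonium oxygen: an equatorial C10 is anti to C6 about O–C7 and can be reached only by a vinyl terminus turned away from C6, which gives the E olefin, whereas an axial C10 would give Z; in 18 the C6 silyloxy group is pseudoaxial (cis to the equatorial vinyl group) and syn-1,3 to the axial site on oxygen, which should disfavour the axial ylide. Selectivity for oxygen over the C4=C5 π bond is expected because the equatorial C3 side chain holds the carbenoid in the ring plane beside the oxygen and away from the π face, and because the electron-poor ligand set favours ylide formation and the concerted [2,3]-shift over cyclopropanation, 1,2-hydride shift from C14 and [1,2]-shift. The ring olefin cannot act as the migrating allyl group, because C10 is tied to C3 by the C1–C2 bridge.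

Step 15
Reactants: 21 (3S,4Z,6S,7E,10S)-6-(tert-butyldimethylsilyloxy)-3,10-epoxy-4,10-dimethylcyclodeca-4,7-dien-1-one
Product: 23 (2Z,4Z,6S,7E,10S)-6-(tert-butyldimethylsilyloxy)-3,10-epoxy-4,10-dimethylcyclodeca-2,4,7-trien-1-one, via silyl enol ether 22 (not isolated)
Conditions: LiN(SiMe3)2, Me3SiCl, THF, −78 °C; then Pd(OAc)2 (1.1 equiv), MeCN, rt
Reagents that add atoms: none
Why: Saegusa–Ito dehydrogenation: the ketone can enolise only toward C2 because C10 is quaternary, and the palladium enolate loses the C3 hydrogen to give the 3(2H)-furanone. Ring opening by β-elimination of the C3 oxygen is disfavoured because that C–O bond lies in the plane of the five-membered enolate.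

Step 16
Reactants: 23 (2Z,4Z,6S,7E,10S)-6-(tert-butyldimethylsilyloxy)-3,10-epoxy-4,10-dimethylcyclodeca-2,4,7-trien-1-one
Product: 24 (2Z,4Z,6S,7E,10S)-3,10-epoxy-6-hydroxy-4,10-dimethylcyclodeca-2,4,7-trien-1-one
Conditions: Bu4NF, AcOH (1:1), THF, 0 °C to rt
Reagents that add atoms: none
Why: Fluoride cleaves the silyl ether; buffering with acetic acid keeps the base-labile dienone and the bis-allylic alcohol away from free alkoxide.

Step 17
Reactants: 24 (2Z,4Z,6S,7E,10S)-3,10-epoxy-6-hydroxy-4,10-dimethylcyclodeca-2,4,7-trien-1-one; 25 propargyl bromide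
Product: 26 (2Z,4Z,6S,7E,10S)-3,10-epoxy-4,10-dimethyl-6-(prop-2-yn-1-yloxy)cyclodeca-2,4,7-trien-1-one
Conditions: NaH, 25, Bu4NI (cat.), THF, 0 °C to rt
Reagents that add atoms: none
Why: Williamson etherification; after step 15 the ketone has no enolisable α-hydrogen, so the alkoxide is the only anion formed and is trapped by the reactive propargylic halide.

Step 18
Reactants: 26 (2Z,4Z,6S,7E,10S)-3,10-epoxy-4,10-dimethyl-6-(prop-2-yn-1-yloxy)cyclodeca-2,4,7-trien-1-one
Product: 27 (2Z,4Z,6R,7S,8R,10S)-3,10:7,8-diepoxy-4,10-dimethyl-6-(prop-2-yn-1-yloxy)cyclodeca-2,4-dien-1-one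
Conditions: D-fructose-derived Shi ketone (30 mol %), KHSO5 (as 2KHSO5·KHSO4·K2SO4), K2CO3, Bu4NHSO4, MeCN/CH2(OMe)2/aq. Na2B4O7 buffer, 0 °C
Reagents that add atoms: potassium peroxymonosulfate, [K+].[O-]S(=O)(=O)OO
Why: Shi epoxidation: the chiral dioxirane epoxidises trans-disubstituted olefins with high face selectivity, and the D-fructose-derived ketone gives the (R,R)-type epoxide, here 7S,8R, which sets C8. The isolated, strained E olefin should react in preference to the electron-poor dienone and the alkyne.

Step 19
Reactants: 27 (2Z,4Z,6R,7S,8R,10S)-3,10:7,8-diepoxy-4,10-dimethyl-6-(prop-2-yn-1-yloxy)cyclodeca-2,4-dien-1-one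
Product: 28 the (6R,7R,8R,10S)-8-hydroxy methylene tetrahydrofuran (target skeleton with C12 as CH2 and a free 8-hydroxyl)
Conditions: Cp2TiCl2 (2.5 equiv), Zn dust, THF, rt; slow addition of 27; then 1 M HCl
Reagents that add atoms: none
Why: Cp2TiCl (trivalent titanium, formed from Cp2TiCl2 and Zn) opens the epoxide homolytically at C7, the carbon next to the ether-bearing C6, as is usual for 2,3-epoxy alcohol derivatives; the C7 radical closes 5-exo-dig on the alkyne and the vinyl radical takes a hydrogen from THF. The ring bonds C6–C5 and C7–C8 should take the trans arrangement on the new five-membered ring, which sets C7, while C8 keeps its oxygen with retention.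

Step 20
Reactants: 28 the (6R,7R,8R,10S)-8-hydroxy methylene tetrahydrofuran; 29 (R)-2-methylbutanoic acid
Product: 30 the 8-O-[(2R)-2-methylbutanoyl] ester of 28
Conditions: 29 (1.5 equiv), DCC, DMAP (10 mol %), CH2Cl2, 0 °C to rt
Reagents that add atoms: none
Why: Steglich esterification of the secondary alcohol with retention at C8; low temperature and catalytic DMAP keep the α-stereocentre of the acyl group intact.

Step 21
Reactants: 30 the 8-O-[(2R)-2-methylbutanoyl] ester of 28
Product: 31 CNP0174601.3 (target)
Conditions: CrO3·2C5H5N (15 equiv), CH2Cl2, rt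
Reagents that add atoms: chromium trioxide, O=[Cr](=O)=O
Why: Chromium-mediated allylic oxidation (Collins-type) of the C12 methylene, which is both allylic and α to the ether oxygen, gives the α-methylene lactone; this is the established finish for methylene tetrahydrofurans made by radical cyclisation. The other allylic positions are tertiary or deactivated by the dienone.

## Compound list

1 | 3-methylfuran-2-carboxylic acid | Cc1ccoc1C(=O)O | starting material
2 | 3-methylfuran-2-carbonyl chloride | Cc1ccoc1C(=O)Cl | intermediate
3 | 2-diazo-1-(3-methylfuran-2-yl)ethan-1-one | Cc1ccoc1C(=O)C=[N+]=[N-] | intermediate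
4 | methyl 2-(3-methylfuran-2-yl)acetate | Cc1ccoc1CC(=O)OC | intermediate
5 | methyl 2-(5-formyl-3-methylfuran-2-yl)acetate | Cc1cc(C=O)oc1CC(=O)OC | intermediate
6 | vinylmagnesium bromide | C=C[Mg]Br | starting material
7 | bromomagnesium alkoxide of the racemic furyl vinyl carbinol | C=CC(O[Mg]Br)c1cc(C)c(CC(=O)OC)o1 | intermediate
8 | methyl 2-[5-(1-acetoxyprop-2-en-1-yl)-3-methylfuran-2-yl]acetate (racemic) | C=CC(OC(C)=O)c1cc(C)c(CC(=O)OC)o1 | intermediate
9 | methyl 2-{5-[(1R)-1-hydroxyprop-2-en-1-yl]-3-methylfuran-2-yl}acetate | C=C[C@@H](O)c1cc(C)c(CC(=O)OC)o1 | intermediate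
10 | methyl 2-[(6R)-6-ethenyl-2-hydroxy-3-methyl-5-oxo-5,6-dihydro-2H-pyran-2-yl]acetate (hemiketal, both epimers at C2) | C=C[C@H]1OC(O)(CC(=O)OC)C(C)=CC1=O | intermediate
11 | methyl 2-[(2S,6R)-6-ethenyl-3-methyl-5-oxo-5,6-dihydro-2H-pyran-2-yl]acetate | C=C[C@H]1O[C@@H](CC(=O)OC)C(C)=CC1=O | intermediate
12 | methyl 2-[(2S,5S,6R)-6-ethenyl-5-hydroxy-3-methyl-5,6-dihydro-2H-pyran-2-yl]acetate | C=C[C@H]1O[C@@H](CC(=O)OC)C(C)=C[C@@H]1O | intermediate
13 | methyl 2-[(2S,5R,6R)-6-ethenyl-3-methyl-5-(4-nitrobenzoyloxy)-5,6-dihydro-2H-pyran-2-yl]acetate | C=C[C@H]1O[C@@H](CC(=O)OC)C(C)=C[C@H]1OC(=O)c2ccc(cc2)[N+](=O)[O-] | intermediate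
14 | methyl 2-[(2S,5R,6R)-6-ethenyl-5-hydroxy-3-methyl-5,6-dihydro-2H-pyran-2-yl]acetate | C=C[C@H]1O[C@@H](CC(=O)OC)C(C)=C[C@H]1O | intermediate
15 | methyl 2-[(2S,5R,6R)-5-(tert-butyldimethylsilyloxy)-6-ethenyl-3-methyl-5,6-dihydro-2H-pyran-2-yl]acetate | C=C[C@H]1O[C@@H](CC(=O)OC)C(C)=C[C@H]1O[Si](C)(C)C(C)(C)C | intermediate
16 | 2-[(2S,5R,6R)-5-(tert-butyldimethylsilyloxy)-6-ethenyl-3-methyl-5,6-dihydro-2H-pyran-2-yl]acetic acid | C=C[C@H]1O[C@@H](CC(=O)O)C(C)=C[C@H]1O[Si](C)(C)C(C)(C)C | intermediate
17 | 2-[(2S,5R,6R)-5-(tert-butyldimethylsilyloxy)-6-ethenyl-3-methyl-5,6-dihydro-2H-pyran-2-yl]acetyl chloride | C=C[C@H]1O[C@@H](CC(=O)Cl)C(C)=C[C@H]1O[Si](C)(C)C(C)(C)C | intermediate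
18 | 1-[(2S,5R,6R)-5-(tert-butyldimethylsilyloxy)-6-ethenyl-3-methyl-5,6-dihydro-2H-pyran-2-yl]-3-diazobutan-2-one (all-cis dihydropyran diazo ketone) | C=C[C@H]1O[C@@H](CC(=O)C(C)=[N+]=[N-])C(C)=C[C@H]1O[Si](C)(C)C(C)(C)C | intermediate
19 | copper carbenoid at C10 derived from 18 (hexafluoroacetylacetonate ligands on copper not drawn) | C=C[C@H]1O[C@@H](CC(=O)C(C)=[Cu])C(C)=C[C@H]1O[Si](C)(C)C(C)(C)C | intermediate
20 | bicyclic oxonium ylide (O bonded to C3, C7 and C10; configuration at oxygen not fixed) | C=C[C@H]1[O+]2[C@@H](CC(=O)[C-]2C)C(C)=C[C@H]1O[Si](C)(C)C(C)(C)C | intermediate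
21 | (3S,4Z,6S,7E,10S)-6-(tert-butyldimethylsilyloxy)-3,10-epoxy-4,10-dimethylcyclodeca-4,7-dien-1-one | CC(C)(C)[Si](C)(C)O[C@@H]1/C=C(/C)[C@@H]2CC(=O)[C@](C)(C/C=C/1)O2 | intermediate
22 | trimethylsilyl enol ether of 21 (C1=C2, C1–OSiMe3) | CC(C)(C)[Si](C)(C)O[C@@H]1/C=C(/C)[C@@H]2C=C(O[Si](C)(C)C)[C@](C)(C/C=C/1)O2 | intermediate
23 | (2Z,4Z,6S,7E,10S)-6-(tert-butyldimethylsilyloxy)-3,10-epoxy-4,10-dimethylcyclodeca-2,4,7-trien-1-one | CC(C)(C)[Si](C)(C)O[C@@H]1/C=C(/C)C2=CC(=O)[C@](C)(C/C=C/1)O2 | intermediate
24 | (2Z,4Z,6S,7E,10S)-3,10-epoxy-6-hydroxy-4,10-dimethylcyclodeca-2,4,7-trien-1-one | O[C@@H]1/C=C(/C)C2=CC(=O)[C@](C)(C/C=C/1)O2 | intermediate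
25 | propargyl bromide (3-bromoprop-1-yne) | C#CCBr | starting material
26 | (2Z,4Z,6S,7E,10S)-3,10-epoxy-4,10-dimethyl-6-(prop-2-yn-1-yloxy)cyclodeca-2,4,7-trien-1-one | C#CCO[C@@H]1/C=C(/C)C2=CC(=O)[C@](C)(C/C=C/1)O2 | intermediate
27 | (2Z,4Z,6R,7S,8R,10S)-3,10:7,8-diepoxy-4,10-dimethyl-6-(prop-2-yn-1-yloxy)cyclodeca-2,4-dien-1-one | C#CCO[C@@H]1/C=C(/C)C2=CC(=O)[C@](C)(C[C@H]3O[C@H]13)O2 | intermediate
28 | (6R,7R,8R,10S)-8-hydroxy methylene tetrahydrofuran (target skeleton with C12 as CH2, free 8-OH) | C=C1CO[C@@H]2/C=C(/C)C3=CC(=O)[C@](C)(C[C@@H](O)[C@@H]12)O3 | intermediate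
29 | (R)-2-methylbutanoic acid | CC[C@@H](C)C(=O)O | starting material
30 | 8-O-[(2R)-2-methylbutanoyl] ester of 28 | C=C1CO[C@@H]2/C=C(/C)C3=CC(=O)[C@](C)(C[C@@H](OC(=O)[C@H](C)CC)[C@@H]12)O3 | intermediate
31 | CNP0174601.3 | C=C1C(=O)O[C@@H]2/C=C(/C)C3=CC(=O)[C@](C)(C[C@@H](OC(=O)[C@H](C)CC)[C@@H]12)O3 | target

## Step count and least certain steps

Total: 21 steps. Longest linear sequence: 21 steps (1 to 31).

**Step 14 (key step).** The most likely failure is partition of the ylide between its two invertomers at oxygen, which would give the Z C7=C8 isomer in part or in the main. Behind that come interception of the carbenoid by the C4=C5 π bond (cyclopropanation), 1,2-hydride migration from the C14 methyl to a vinyl ketone, and a [1,2]-shift. The fallback does not try to force the E geometry but carries the Z olefin through different chemistry. It sets out from 18, whose rearrangement would then give the (7Z)-isomer of 21 F1. Saegusa–Ito dehydrogenation as in step 15 gives the (7Z)-isomer of 23 F2, and buffered Bu4NF gives the (7Z)-allylic alcohol F3. Hydroxyl-directed epoxidation (VO(acac)2, t-BuOOH) of this Z allylic alcohol is expected, through 1,3-allylic strain, to give the threo cis-epoxy alcohol F4, in which C8 is configured as in 28. Propargylation (NaH, 25) gives the cis-epoxy propargyl ether F5, and Cp2TiCl opens it to the same C7 radical as from 27, so the route is rejoined at 28.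

**Step 18.** The most likely failure is poor or reversed facial selectivity. Only the outer face of an E olefin in a medium ring is open, and the conformer that keeps the C6 substituent outside exposes the face leading to the other epoxide, so the chiral ketone may be overruled by the ring. The fallback accepts that epoxide and corrects C8 later by SN2 inversion. It sets out from 26, which would give the 7,8-epoxide on the opposite face F6. Cp2TiCl cyclisation as in step 19 gives the 8-epimer of 28 F7. Mitsunobu reaction (4-nitrobenzoic acid, PPh3, DIAD) gives the 4-nitrobenzoate with the natural C8 configuration F8, and K2CO3 in MeOH returns the route to 28.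

**Step 19.** The most likely failure is interception of the C7 radical before it reaches the alkyne. It could add transannularly to C3 of the dienone (a 5-exo closure through the cis C4=C5 unit that gives a stabilised α-keto radical), the dienone could be reduced by excess Cp2TiCl, or the radical could be trapped by a second Cp2TiCl and eliminate back to the olefin. A cis ring fusion is a further possibility. The fallback builds the oxygen heterocycle before the furanone exists, so that no radical acceptor is present. It sets out from 21. Buffered Bu4NF gives the 6-hydroxy ketone F9, and propargylation under neutral conditions (25, Ag2O) gives the propargyl ether F10. Shi epoxidation as in step 18 gives the 7,8-epoxide F11 (here the strained E olefin must outrun the unconjugated C4=C5). Cp2TiCl gives the methylene tetrahydrofuran hydroxy ketone F12. Soft enolisation (Me3SiOTf, Et3N, which also silylates the 8-hydroxyl in passing), Pd(OAc)2 and a mild acidic work-up then give 28.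

**Step 21.** The most likely failure is lack of site selectivity or degradation during long exposure to excess hexavalent chromium: attack at C6–H (allylic and α to oxygen) or at the C15 methyl, or loss of the dienone. The fallback carries C12 at the acetal oxidation level from the start of the annulation, so that no C–H oxidation is needed at the end. It sets out from 24. Transacetalisation with 3,3-diethoxyprop-1-yne (pyridinium 4-toluenesulfonate, toluene) gives the mixed propargylic acetal F13. Shi epoxidation gives its 7,8-epoxide F14, and Cp2TiCl gives the 12-ethoxy analogue of 28 F15. Esterification with 29 as in step 20 gives the 12-ethoxy analogue of 30 F16, and Jones oxidation (CrO3, H2SO4, acetone, 0 °C) converts the cyclic acetal directly into the lactone 31.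

## Further compounds

F1 | step 14 | (7Z)-isomer of 21 | CC(C)(C)[Si](C)(C)O[C@@H]1/C=C(/C)[C@@H]2CC(=O)[C@](C)(C/C=C\1)O2
F2 | step 14 | (7Z)-isomer of 23 | CC(C)(C)[Si](C)(C)O[C@@H]1/C=C(/C)C2=CC(=O)[C@](C)(C/C=C\1)O2
F3 | step 14 | (7Z)-isomer of 24 | O[C@@H]1/C=C(/C)C2=CC(=O)[C@](C)(C/C=C\1)O2
F4 | step 14 | cis-7,8-epoxy alcohol from F3 (threo to the C6 hydroxyl, C8 as in 28) | O[C@@H]1/C=C(/C)C2=CC(=O)[C@](C)(C[C@H]3O[C@@H]13)O2
F5 | step 14 | 6-O-propargyl ether of F4 | C#CCO[C@@H]1/C=C(/C)C2=CC(=O)[C@](C)(C[C@H]3O[C@@H]13)O2
F6 | step 18 | trans-7,8-epoxide of 26 on the opposite face (epimer of 27 at C7 and C8) | C#CCO[C@@H]1/C=C(/C)C2=CC(=O)[C@](C)(C[C@@H]3O[C@@H]13)O2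
F7 | step 18 | 8-epimer of 28 | C=C1CO[C@@H]2/C=C(/C)C3=CC(=O)[C@](C)(C[C@H](O)[C@@H]12)O3
F8 | step 18 | 8-O-(4-nitrobenzoyl) derivative of 28 | C=C1CO[C@@H]2/C=C(/C)C3=CC(=O)[C@](C)(C[C@@H](OC(=O)c4ccc(cc4)[N+](=O)[O-])[C@@H]12)O3
F9 | step 19 | 6-hydroxy ketone (desilylated 21) | O[C@@H]1/C=C(/C)[C@@H]2CC(=O)[C@](C)(C/C=C/1)O2
F10 | step 19 | 6-O-propargyl ether of F9 | C#CCO[C@@H]1/C=C(/C)[C@@H]2CC(=O)[C@](C)(C/C=C/1)O2
F11 | step 19 | 7,8-epoxide of F10 (configured as in 27) | C#CCO[C@@H]1/C=C(/C)[C@@H]2CC(=O)[C@](C)(C[C@H]3O[C@H]13)O2
F12 | step 19 | 2,3-dihydro analogue of 28 (C1 ketone, C2 methylene, C3–H) | C=C1CO[C@@H]2/C=C(/C)[C@@H]3CC(=O)[C@](C)(C[C@@H](O)[C@@H]12)O3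
F13 | step 21 | 1-ethoxyprop-2-yn-1-yl ether of 24 (mixed acetal, both epimers at the acetal carbon) | CCOC(C#C)O[C@@H]1/C=C(/C)C2=CC(=O)[C@](C)(C/C=C/1)O2
F14 | step 21 | 7,8-epoxide of F13 (configured as in 27) | CCOC(C#C)O[C@@H]1/C=C(/C)C2=CC(=O)[C@](C)(C[C@H]3O[C@H]13)O2
F15 | step 21 | 12-ethoxy analogue of 28 (cyclic acetal) | C=C1C(OCC)O[C@@H]2/C=C(/C)C3=CC(=O)[C@](C)(C[C@@H](O)[C@@H]12)O3
F16 | step 21 | 12-ethoxy analogue of 30 | C=C1C(OCC)O[C@@H]2/C=C(/C)C3=CC(=O)[C@](C)(C[C@@H](OC(=O)[C@H](C)CC)[C@@H]12)O3
A1 | alternative 1 | open-chain iodoalkyne aldehyde (C10 triethylsilyl ether, lactone and C8 ester in place) | C=C1C(=O)O[C@H](/C=C(/C)C#CI)[C@H]1[C@H](OC(=O)[C@H](C)CC)C[C@](C)(O[Si](CC)(CC)CC)C=O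
A2 | alternative 1 | ten-membered cyclic enynol | C=C1C(=O)O[C@@H]2/C=C(/C)C#C[C@@H](O)[C@@](C)(O[Si](CC)(CC)CC)C[C@@H](OC(=O)[C@H](C)CC)[C@@H]12
A3 | alternative 2 | 8-hydroxy methylene tetrahydrofuran (same structure as 28) | C=C1CO[C@@H]2/C=C(/C)C3=CC(=O)[C@](C)(C[C@@H](O)[C@@H]12)O3
A4 | alternative 3 | furanone aldehyde with (Z)-2-(bromomethyl)enoate side chain | COC(=O)/C(CBr)=C/[C@H](O[Si](C)(C)C(C)(C)C)/C=C(/C)C1=CC(=O)[C@](C)(CC=O)O1
A5 | alternative 3 | macrocyclic 8-hydroxy 6-silyloxy methylene ester | C=C(C(=O)OC)[C@H]1[C@H](O[Si](C)(C)C(C)(C)C)/C=C(/C)C2=CC(=O)[C@](C)(C[C@H]1O)O2
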